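## Retrosynthetic overview

- Eritrichin comes from one global O-dealkylation (4 OMe, 2 OBn, 1 CO2Bn) of the fully protected ester.
- The key disconnection is the acyl C–O bond between the naphthalene C2 carboxyl and the secondary oxygen of protected (R)-danshensu. The acyl partner is not the naphthoic acid but its isomer, an α-veratrylidene-γ-veratryl enol lactone.
- The enol lactone comes from a Perkin-type condensation of 4-(3,4-dimethoxyphenyl)-4-oxobutanoic acid with veratraldehyde. The alcohol comes from tribenzylation of natural sodium (R)-danshensu, so the stereocentre is bought and never touched.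
- Ring order: the three benzene rings are bought. The butenolide ring is made first and is opened in the C–O-forming step. The second naphthalene ring (C1–C4) then closes last, in the same flask.

Assumption: sodium (R)-danshensu (salvianic acid A sodium, natural R form, a bulk botanical/fermentation product) and 4-(3,4-dimethoxyphenyl)-4-oxobutanoic acid are taken as cheap commercial materials, and the ee of the former is checked by chiral HPLC after benzylation.

## Route

Step 1
Reactants: 1 4-(3,4-dimethoxyphenyl)-4-oxobutanoic acid; 2 3,4-dimethoxybenzaldehyde (veratraldehyde)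
Product: 4 (3E)-3-(3,4-dimethoxybenzylidene)-5-(3,4-dimethoxyphenyl)furan-2(3H)-one, via 5-(3,4-dimethoxyphenyl)furan-2(3H)-one 3 (not isolated)
Conditions: Ac2O, NaOAc (1 equiv), 100 °C, 2 h; crystallise from EtOH
Reagents that add atoms: none
Why: Perkin-type condensation in which Ac2O cyclodehydrates the γ-keto acid to enol lactone 3, whose acidic C3 methylene condenses with the aldehyde and eliminates to the thermodynamically preferred E-arylidene (aryl anti to the lactone C=O, syn to C4–H); no stereocentre is formed.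

Step 2
Reactants: 5 sodium (2R)-3-(3,4-dihydroxyphenyl)-2-hydroxypropanoate (sodium (R)-danshensu)
Product: 6 benzyl (2R)-3-[3,4-bis(benzyloxy)phenyl]-2-hydroxypropanoate
Conditions: BnBr (3.3 equiv), K2CO3 (2.5 equiv), DMF, N2, rt→40 °C
Reagents that add atoms: benzyl bromide, BrCc1ccccc1
Why: Williamson ether synthesis plus carboxylate SN2 alkylation, in which K2CO3 ionises only the two phenols and the carboxylate is already ionic, so the secondary alcohol stays free and the chiral-pool (R)-centre is not touched.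

Step 3
Reactants: 4 (3E)-3-(3,4-dimethoxybenzylidene)-5-(3,4-dimethoxyphenyl)furan-2(3H)-one (1.1 equiv); 6 benzyl (2R)-3-[3,4-bis(benzyloxy)phenyl]-2-hydroxypropanoate
Product: 8 benzyl (2R)-3-[3,4-bis(benzyloxy)phenyl]-2-{[4-(3,4-dimethoxyphenyl)-6,7-dimethoxynaphthalene-2-carbonyl]oxy}propanoate, via benzyl (2R)-3-[3,4-bis(benzyloxy)phenyl]-2-{[(2E)-2-(3,4-dimethoxybenzylidene)-4-(3,4-dimethoxyphenyl)-4-oxobutanoyl]oxy}propanoate 7 (not isolated)
Conditions: (i) DMAP (20 mol %), dry DCE, 70 °C; (ii) same flask, TFA (25 vol %), 0 °C→rt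
Reagents that add atoms: none
Why: Proposed new method: alcoholytic benzannulation, in which enol lactone 4 serves as a latent, self-activated 2-naphthoyl donor: DMAP adds to the lactone C=O (an enol ester whose leaving group, an aryl-ketone enolate, is phenoxide-like, enol pKa about 10), the acylpyridinium is trapped by the free secondary OH of 6 to form the ester C–O bond, ketonisation to 7 makes this irreversible, and acid then drives Friedel–Crafts hydroxyalkylation of the unmasked ketone by C6 of the veratrylidene ring (para to OMe and held next to the CH2C(=O)Ar arm by the E-alkene) followed by loss of water to the aromatic ring; the C–O and C–H bonds at the stereocentre are never broken, so (R) is retained; the closest known reaction types are DMAP-catalysed acylation of alcohols with enol esters and the acid-induced isomerisation of such arylidene butenolides to 4-aryl-2-naphthoic acids (or their simple alkyl esters in a solvent alcohol with mineral acid), but a stoichiometric, chiral, functionalised secondary α-hydroxy ester has not been used as the nucleophile and the two catalytic regimes have not been run in sequence.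

Step 4
Reactants: 8 benzyl (2R)-3-[3,4-bis(benzyloxy)phenyl]-2-{[4-(3,4-dimethoxyphenyl)-6,7-dimethoxynaphthalene-2-carbonyl]oxy}propanoate
Product: 9 eritrichin, (2R)-3-(3,4-dihydroxyphenyl)-2-{[4-(3,4-dihydroxyphenyl)-6,7-dihydroxynaphthalene-2-carbonyl]oxy}propanoic acid
Conditions: BBr3 (12 equiv), CH2Cl2, −78→0 °C; then ice/H2O; C18 chromatography (H2O/MeCN, 0.1 % HCO2H) under Ar
Reagents that add atoms: none
Why: BBr3 Lewis-acid dealkylation, in which bromide attacks the unhindered methyl and benzyl carbons of the boron-complexed ethers and of the benzyl ester far faster than the secondary carbon of the naphthoate at or below 0 °C, so all seven groups fall in one operation and the stereocentre is untouched.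

## Compound list

1 | 4-(3,4-dimethoxyphenyl)-4-oxobutanoic acid | COc1ccc(C(=O)CCC(=O)O)cc1OC | starting material
2 | 3,4-dimethoxybenzaldehyde (veratraldehyde) | COc1ccc(C=O)cc1OC | starting material
3 | 5-(3,4-dimethoxyphenyl)furan-2(3H)-one | COc1ccc(C2=CCC(=O)O2)cc1OC | intermediate (not isolated)
4 | (3E)-3-(3,4-dimethoxybenzylidene)-5-(3,4-dimethoxyphenyl)furan-2(3H)-one | COc1ccc(/C=C2\C=C(c3ccc(OC)c(OC)c3)OC2=O)cc1OC | intermediate
5 | sodium (2R)-3-(3,4-dihydroxyphenyl)-2-hydroxypropanoate (sodium (R)-danshensu) | O[C@H](Cc1ccc(O)c(O)c1)C(=O)[O-].[Na+] | starting material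
6 | benzyl (2R)-3-[3,4-bis(benzyloxy)phenyl]-2-hydroxypropanoate | O[C@H](Cc1ccc(OCc2ccccc2)c(OCc2ccccc2)c1)C(=O)OCc1ccccc1 | intermediate
7 | benzyl (2R)-3-[3,4-bis(benzyloxy)phenyl]-2-{[(2E)-2-(3,4-dimethoxybenzylidene)-4-(3,4-dimethoxyphenyl)-4-oxobutanoyl]oxy}propanoate | COc1ccc(/C=C(\CC(=O)c2ccc(OC)c(OC)c2)C(=O)O[C@H](Cc2ccc(OCc3ccccc3)c(OCc3ccccc3)c2)C(=O)OCc2ccccc2)cc1OC | intermediate (not isolated)
8 | benzyl (2R)-3-[3,4-bis(benzyloxy)phenyl]-2-{[4-(3,4-dimethoxyphenyl)-6,7-dimethoxynaphthalene-2-carbonyl]oxy}propanoate | O=C(O[C@H](Cc1ccc(OCc2ccccc2)c(OCc2ccccc2)c1)C(=O)OCc1ccccc1)c1cc(-c2ccc(OC)c(OC)c2)c2cc(OC)c(OC)cc2c1 | intermediate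
9 | eritrichin | O=C(O[C@H](Cc1ccc(O)c(O)c1)C(=O)O)c1cc(-c2ccc(O)c(O)c2)c2cc(O)c(O)cc2c1 | target

## Step count and risks

Total step count: 4. Longest linear sequence: 3 (1 + 2 → 4 → 8 → 9; the branch 5 → 6 → 8 → 9 is equally long).

**1. Step 3 (the proposed new step).**
- Risk: the hindered, electron-poor OH of 6 may open 4 too slowly. Traces of acid or water may also divert 4 to the free naphthoic acid before the C–O bond is made.
- Fallback (known chemistry only): it sets out from 4. Refluxing HCl/AcOH isomerises 4 to 4-(3,4-dimethoxyphenyl)-6,7-dimethoxy-2-naphthoic acid F1. Steglich esterification of this acid with 6 (DCC, cat. DMAP, CH2Cl2, 0 °C→rt) proceeds with retention at the carbinol carbon and comes back to the route at 8.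

**2. Step 4.**
- Risk: bromide may attack the activated α-carbon and cleave the internal ester. The sevenfold dealkylation may be incomplete, or the liberated catechols may be C-benzylated.
- Fallback: exchange the protecting groups before the coupling so that the last step is a neutral hydrogenolysis. It sets out from 4 and comes back at 9.
  - 4 is isomerised to F1 as above.
  - BBr3 (CH2Cl2, −78 °C→rt) demethylates F1, with no sensitive ester present, to 4-(3,4-dihydroxyphenyl)-6,7-dihydroxy-2-naphthoic acid F2.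
  - BnBr/K2CO3/DMF gives benzyl 4-[3,4-bis(benzyloxy)phenyl]-6,7-bis(benzyloxy)-2-naphthoate F3.
  - LiOH (THF/MeOH/H2O, 50 °C) gives 4-[3,4-bis(benzyloxy)phenyl]-6,7-bis(benzyloxy)-2-naphthoic acid F4.
  - DCC/DMAP coupling with 6 gives benzyl (2R)-3-[3,4-bis(benzyloxy)phenyl]-2-({4-[3,4-bis(benzyloxy)phenyl]-6,7-bis(benzyloxy)naphthalene-2-carbonyl}oxy)propanoate F5.
  - H2 (1 atm), Pd/C, THF/MeOH removes all seven benzyl groups and gives 9.

**3. Step 1.**
- Risk: the yield may be only moderate because 3 self-condenses or forms tar. E/Z mixtures would also slow the later ring closure.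
- Fallback: build the arylidene first and the ketone second. It sets out from 2 and comes back at 4.
  - Wittig olefination of 2 with (triphenylphosphoranylidene)succinic anhydride (PhMe, 80 °C) gives (3E)-3-(3,4-dimethoxybenzylidene)oxolane-2,5-dione F6.
  - Friedel–Crafts acylation of veratrole with this anhydride (AlCl3, CH2Cl2, 0 °C) occurs at the non-conjugated carbonyl. It gives (2E)-2-(3,4-dimethoxybenzylidene)-4-(3,4-dimethoxyphenyl)-4-oxobutanoic acid F7.
  - Brief warming in Ac2O/NaOAc cyclodehydrates F7 to 4.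

## Further compounds

F1 | step 3 | 4-(3,4-dimethoxyphenyl)-6,7-dimethoxy-2-naphthoic acid | O=C(O)c1cc(-c2ccc(OC)c(OC)c2)c2cc(OC)c(OC)cc2c1
F2 | step 4 | 4-(3,4-dihydroxyphenyl)-6,7-dihydroxy-2-naphthoic acid | O=C(O)c1cc(-c2ccc(O)c(O)c2)c2cc(O)c(O)cc2c1
F3 | step 4 | benzyl 4-[3,4-bis(benzyloxy)phenyl]-6,7-bis(benzyloxy)-2-naphthoate | O=C(OCc1ccccc1)c1cc(-c2ccc(OCc3ccccc3)c(OCc3ccccc3)c2)c2cc(OCc3ccccc3)c(OCc3ccccc3)cc2c1
F4 | step 4 | 4-[3,4-bis(benzyloxy)phenyl]-6,7-bis(benzyloxy)-2-naphthoic acid | O=C(O)c1cc(-c2ccc(OCc3ccccc3)c(OCc3ccccc3)c2)c2cc(OCc3ccccc3)c(OCc3ccccc3)cc2c1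
F5 | step 4 | benzyl (2R)-3-[3,4-bis(benzyloxy)phenyl]-2-({4-[3,4-bis(benzyloxy)phenyl]-6,7-bis(benzyloxy)naphthalene-2-carbonyl}oxy)propanoate | O=C(O[C@H](Cc1ccc(OCc2ccccc2)c(OCc2ccccc2)c1)C(=O)OCc1ccccc1)c1cc(-c2ccc(OCc3ccccc3)c(OCc3ccccc3)c2)c2cc(OCc3ccccc3)c(OCc3ccccc3)cc2c1
F6 | step 1 | (3E)-3-(3,4-dimethoxybenzylidene)oxolane-2,5-dione | COc1ccc(/C=C2\CC(=O)OC2=O)cc1OC
F7 | step 1 | (2E)-2-(3,4-dimethoxybenzylidene)-4-(3,4-dimethoxyphenyl)-4-oxobutanoic acid | COc1ccc(/C=C(\CC(=O)c2ccc(OC)c(OC)c2)C(=O)O)cc1OC
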